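(The data are calculated for an exercise, and the scatter is random.)

Read the constants off the readings first; both flasks are reckoned with them below.

| setting | Wednesday's | Sunday's | Thursday's | alder | ash |
|---|---|---|---|---|---|
| starting material | 0.012 M | 0.012 M | 0.020 M | 0.012 M | 0.050 M |
| reagent | 0.018 M | 0.087 M | 0.0144 M | 0.0144 M | 0.0600 M |
| remark | run made earlier | run made earlier | run made earlier |  |  |
| time |  |  |  | 3.0 min | 0.80 min |

| run | time / s | target / % |
|---|---|---|
| Wednesday's | 20.0 | 2.8 |
| Wednesday's | 40.0 | 2.7 |
| Wednesday's | 50.0 | 4.6 |
| Wednesday's | 80.0 | 5.8 |
| Wednesday's | 90.0 | 7.5 |
| Wednesday's | 120 | 10.3 |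
| Sunday's | 20.0 | 19.7 |
| Sunday's | 40.0 | 33.8 |
| Sunday's | 50.0 | 39.4 |
| Sunday's | 80.0 | 52.0 |
| Sunday's | 90.0 | 54.1 |
| Sunday's | 120 | 60.1 |
| Thursday's | 10.0 | 0.4 |
| Thursday's | 20.0 | 0.8 |
| Thursday's | 40.0 | 1.7 |
| Thursday's | 60.0 | 2.3 |
| Thursday's | 120 | 4.3 |

(scatter of a reading: 0.5 percentage points)

- the flask that ends with the higher amount of target, in percent of the starting material charged, or "neither" when 2 percentage points or less lies between them (alder / ash / neither)
- final target, as a percentage of the starting material charged, in alder
- final target, as a percentage of the starting material charged, in ash

- what was read earlier has a scatter of 0.5 percentage points, one standard deviation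
- steps under discussion: starting material + reagent -> intermediate B; reagent + intermediate A -> side product; starting material -> intermediate A; reagent + intermediate B -> target

Start from Sunday's run, where reagent stands at 7.25 times the starting material. Treat its level as fixed there, so that reagent + intermediate B → target is pseudo-first-order. Over equal spells of 0.667 min, target gains 18 percentage points and then 8.1 points. These readings, with their scatter, give a rate of 0.0202 s⁻¹ and a plateau of 66.6%. Call that rate, scaled by a flask's reagent and multiplied by its time, the lifetime count of intermediate B. Read the plateau as the share of starting material taking the reagent route, and scale its odds, 1.99 on Sunday's run, with reagent too. This gives shares of 24.8% in alder and 57.9% in ash.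

Now solve two extreme flasks. Hold reagent at its charge: alder counts 0.603 lifetimes and makes 11.2%, while ash counts 0.670 and makes 28.3%. Or take reagent equal to the whole charge of starting material off the level at once, keeping the same shares: this reckoning gives alder 2.37% and ash 6.12%. Expect each flask between the two: the first version spends no reagent, the second spends a full charge's worth from the start. My own commitment subtracts the routed share: 9.43% for alder, and for ash 0.347 lifetimes and 17.0%, so I expect ash to make more.

The forecast names ash, with 7% for alder and 14% for ash, where “reagent depletes quickly”. Both its figures lie below mine.

The flask gives ash: 8.82% in alder and 14.1% in ash.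

    starting material + reagent → intermediate B (k = 3.85 M⁻¹ s⁻¹)
    reagent + intermediate A → side product (k = 0.0763 M⁻¹ s⁻¹)
    starting material → intermediate A (k = 0.137 s⁻¹)
    reagent + intermediate B → target (k = 0.231 M⁻¹ s⁻¹)

Falling reagent and the short time act together as part of what holds ash down: with reagent held at its charge ash reaches 29.2% in its time, and left until 8.00 min it reaches 40.3%. My count of 0.347 says the same of ash: at its end it stands partway, holding 41.2% as intermediate B beside 14.1% of target.

Take the neighbour of ash with 0.020 M of starting material. In my reckoning its share stays 57.9% with the reagent charge unchanged, its count rises to 0.541, and so expect 24.2%; that flask gives 22.6%.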